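## The problem

CNP0105552.1 (33) is a bisabolane-type triester whose ring is numbered C1 (OAc), C2 (O-angelate), C3 (methyl, epoxide), C4 (epoxide), C5 (CH2), C6 and whose chain runs from C7 (exocyclic methylene) through C8 (free OH), C9 and C10 (O-angelate) to C11 (dimethylcarbinol). In this numbering the ring carries five stereocentres (1R,2R,3S,4S,6S), and O1, O2, the epoxide oxygen and the C6 side chain all lie on one face ("top face" below). The chain adds a 1,3-anti pair (8R,10R) that is insulated from the ring by the sp2 carbon C7, so the ring centres can control one another but neither C8 nor C10. Five oxygens are present in three states (one acetate, two angelates, two free hydroxyls), and O1/O2 form a cis-diol whose two different esters must not change places. The sensitive groups are the (Z)-2-methylbut-2-enoates (Z to E isomerisation, conjugate addition), the trisubstituted epoxide (acid), esters next to free hydroxyls (acyl migration) and the β-acyloxy carbonyl compounds met on the way (elimination). The enabling feature is the 1,4-cis relation across the ring between the oxygen on C3 and the carbon C7 on C6. Joined, they are the O–C(=O) bridge of a 2-oxabicyclo[2.2.2]octenone, the cycloadduct of a 2-pyrone whose 6-methyl group is the C3 methyl; the alkene left in such an adduct is C1=C2, where the cis-diol is needed, and the dienophile supplies C4 and C5.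

## Retrosynthesis

**C7–C8.** A 1,1-disubstituted alkene next to a secondary carbinol is the retron of an alkenylchromium addition to an aldehyde. Target 33 is therefore traced, through its C11 silyl ether 32, to alkenyl triflate 25 and aldehyde 31. A C8–C9 aldol cut would need an α-methylene ketone on the ring and would leave O8 and O10 to be told apart later. A C6–C7 cut would create a ring stereocentre during fragment union. The chosen cut gives two fragments that already carry their final esters, and the one hydroxyl it creates (O8) is free in the target. The forward step must add to the Si face of 31 under reagent control and spare an epoxide, an acetate and two angelates. The C11 hydroxyl is silylated in 31 only because the free γ-hydroxy aldehyde would close to a lactol.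

**Ring esters.** Fragment 25 is cut at the C2–O acyl bond to hydroxy acetate 22 and mixed anhydride 24. The anhydride is prepared once from angelic acid 23 and serves both angeloylations of the route. Compound 22 is cut at the C1–O acyl bond to cis-diol 20 through cyclic orthoacetate 21. Carrying two different protecting groups on O1 and O2 from the bicyclic stage would cost extra steps and a selective silylation. The orthoester route instead uses ring conformation: the ester is released on the axial oxygen, which is O1 when the C6 substituent is equatorial.

**C7 handle.** Diol 20 comes from bis-silyl ether 19, the alkenyl triflate of methyl ketone 17 (through enolate 18). Ketone 17 comes from N-methoxy-N-methylamide 16 by a single methyl addition. Silyl ethers are chosen because they leave with fluoride; an acetal would need acid, which the epoxide would not survive.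

**Epoxide.** The C4–O bond of 16 is cut to hydroxy mesylate 15, with O3 on the top face and the leaving group on the bottom face. Its precursor, diol 14, arises by aminolysis of bridged lactone 13. That one operation frees O3, turns C7 into the amide and removes the C4 acetate. The forward closure is an SN2 inversion at C4 and needs the trans-diaxial arrangement that the chair with C7 equatorial provides.

**C4 oxygen and the diol.** The C4 acetate 13 comes from methyl ketone 12 by oxygen insertion with retention. Compound 12 is the silylated form of diol 11, and 11 comes from alkene 10 by dihydroxylation on the face syn to the lactone bridge. The diol is made before the oxygen insertion because a peracid would epoxidise C1=C2.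

**Acyl exchange.** Methyl ketone 10 is traced through thioester 9 to imide 8. The thiolate and methylcopper steps are chosen because both leave a strained lactone untouched.

**Key disconnection.** Imide 8 is cut at C5–C6 and C3–C4 into 6-methyl-2H-pyran-2-one 3 and 3-acryloyl-1,3-oxazolidin-2-one 7. This removes the ring, three stereocentres and the face bias for two more in one step and leaves two achiral compounds. The forward reaction must be regioselective (acyl carbon to C4), endo and enantioselective, and must stop before CO2 is lost.

**Starting materials.** Pyrone 3 comes from triflate 2 of 4-hydroxy-6-methyl-2H-pyran-2-one 1. Imide 7 comes from 1,3-oxazolidin-2-one 4 (as its magnesium salt 6) and acryloyl chloride 5.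

**Side chain.** Aldehyde 31 is traced through bis-silyl ether 30, angelate 29 (from diol 28 and the same anhydride 24), primary silyl ether 28 and triol 27 to (3R)-3-hydroxyoxolan-2-one 26. The C10 stereocentre is taken from the chiral pool and is never touched.

## Roads not taken

**Alternative 1:** The cut is at C6–C7 and C1–O. A cyclohexenediol A1 (C1=C6 alkene, free O2 and O3, O4 as a 4-methoxybenzyl ether on the bottom face) would be combined with the side-chain hydroximoyl chloride A2. The nitrile oxide from A2 would add to the bromomagnesium alkoxide of A1 to give the cis-fused isoxazoline A3, which holds the whole carbon skeleton.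
- Merits: alkoxide-directed nitrile oxide cycloaddition to an allylic alcohol is a known reaction type, which the chosen key step is not. The C2 alkoxide should deliver C7 and O1 to its own face. C8 comes from the chiral pool inside A2 instead of being created at the coupling, a real advantage over step 23. O1 is born masked and so is already distinguished from O2.
- Weak points: A1 is itself a ring with a tertiary carbinol and a trans ether and would need a long linear sequence from a pentonolactone. A 1,2-disubstituted cyclohexene is a slow dipolarophile, so the α-silyloxy nitrile oxide may dimerise or lose its C8 configuration. After N–O cleavage the C7 ketone, flanked by the C1 hydroxyl and the C8 silyloxy group, must be methylenated late, with retro-aldol and elimination as competitors.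
- Comparison: against the better C8 control and the known key step, the chosen plan offers a ring made from two achiral compounds in which one step sets three ring stereocentres and templates the other two. Its methylene group enters as a methyl ketone and alkenyl triflate, not by olefination of a hindered β-hydroxy ketone.

**Alternative 2:** The cut is at C1–C2 and C5–C6. Diene A4 would add thermally, endo and anti to the menthyloxy group, to butenolide A5 to give the cis-fused lactone acetal A6.
- Merits: this is a thermal, auxiliary-controlled cycloaddition of an established type and is safer than step 4. C1, C2 and C6 are set as a cis triad at once. O2 arrives alone and protected, so the diol differentiation of steps 14, 15 and 17 does not arise. The C3=C4 alkene is ready for hydroxyl-directed epoxidation from the face of O2.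
- Weak points: C1 arrives bearing the lactone carbonyl carbon, not oxygen, so a carbon must be excised and replaced by oxygen with retention next to the epimerisable C6. At the same time the acetal carbon that is to become C7 must be released from the same ring and raised to the alkenyl unit. The auxiliary is stoichiometric.
- Comparison: the chosen plan also pays for one carbon-to-oxygen exchange (C4, step 9). There, however, the carbon to be removed belongs to the only ketone present, and C7 is already the carbonyl carbon it must be. In return the chosen plan must differentiate O1 from O2 late and rely on an unprecedented cycloaddition.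

**Alternative 3:** The cut is at C2–C3 and C4–C5. Ni(cod)2 (zerovalent nickel) with a chiral binaphthyl bisphosphine would insert alkyne A8 into one enantiotopic acyl–CH2 bond of cyclobutanone A7. The ring would expand to cyclohexenone A9, which carries the C3 methyl, a C4 silyl group, the C2 carbonyl and the C7 ester on C6.
- Merits: it is the shortest access to a six-membered ring with the right carbon substitution, catalytic in metal and chirality. The C7 ester is directly the handle that the chosen plan makes by aminolysis.
- Weak points: only C6 is set. C1 is a bare CH2 and C2 a ketone, so O1, O2 and the epoxide must all be introduced later by substrate control from one remote centre, each with its own selectivity question. The intermolecular enantiotopos-selective insertion is itself without precedent, so the step is no safer than step 4.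
- Comparison: this road reaches a ring sooner but leaves four of five ring stereocentres open. The equally unprecedented step of the chosen plan returns three stereocentres, a face-differentiated alkene for two more, and every ring oxygen or its direct precursor.

Key step: step 4

Remark on step 4: on the square-planar chelate model the (S,S)-t-Bu-box ligand leaves the Re face of the acrylimide α-carbon open and would give the 4S adduct; the 4R adduct 8 therefore calls for the (R,R) ligand.

Assumption for step 23: the (S)-valinol-derived oxazoline–sulfonamide ligand is taken to direct the alkenylchromium to the Si face of 31; if the sense proves opposite, its enantiomer is used.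

Assumption on supply: lactone 26, the lactone form of the D-malic acid chiral pool, is taken as purchasable.

Locants C1–C11 are those defined above; "top face" is the ring face that carries C7.

## Route

Step 1
Reactants: 1 4-hydroxy-6-methyl-2H-pyran-2-one
Product: 2 6-methyl-2-oxo-2H-pyran-4-yl trifluoromethanesulfonate
Conditions: Tf2O, Et3N, CH2Cl2, −78 to 0 °C
Reagents that add atoms: trifluoromethanesulfonic anhydride, O=S(=O)(OS(=O)(=O)C(F)(F)F)C(F)(F)F
Why: O-sulfonylation of the acidic vinylogous acid hydroxyl, which should be clean at low temperature.

Step 2
Reactants: 2 6-methyl-2-oxo-2H-pyran-4-yl trifluoromethanesulfonate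
Product: 3 6-methyl-2H-pyran-2-one
Conditions: Pd(OAc)2 (cat.), PPh3, HCO2H, Et3N, DMF, 60 °C
Reagents that add atoms: none
Why: Palladium-catalysed formate reduction of an enol triflate (oxidative addition, decarboxylation of the formate, reductive elimination) removes the 4-oxygen and leaves the diene intact.

Step 3
Reactants: 4 1,3-oxazolidin-2-one; 5 acryloyl chloride
Product: 7 3-acryloyl-1,3-oxazolidin-2-one, via N-bromomagnesium oxazolidinone 6 (not isolated)
Conditions: MeMgBr, THF, 0 °C; then 5, −78 to 0 °C
Reagents that add atoms: methylmagnesium bromide, C[Mg]Br (magnesium and bromine present in 6 only)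
Why: N-acylation of the magnesium salt of the carbamate; the weakly basic magnesium amide limits anionic polymerisation of the acrylate.

Step 4
Reactants: 3 6-methyl-2H-pyran-2-one; 7 3-acryloyl-1,3-oxazolidin-2-one
Product: 8 3-{[(1R,4R,7R)-1-methyl-3-oxo-2-oxabicyclo[2.2.2]oct-5-en-7-yl]carbonyl}-1,3-oxazolidin-2-one (endo adduct: lactone carbonyl is C7, lactone oxygen on C3, imide on C4 anti to the bridge, alkene C1=C2)
Conditions: [Cu((R,R)-t-Bu-box)](SbF6)2 (10 mol %, divalent copper), CH2Cl2, −20 °C to rt
Reagents that add atoms: none
Why: Proposed new method: the cationic copper complex binds imide 7 as an s-cis two-point chelate and lowers its LUMO, and pyrone 3 adds as the diene in a concerted but asynchronous [4+2] (in the limit, Michael addition of the pyrone α-carbon followed by collapse of the copper enolate onto the oxocarbenium carbon); the closest known reaction types are the thermal or high-pressure Diels–Alder reaction of 2-pyrones with acrylates to isolable bridged lactones and the copper–bis(oxazoline)-catalysed Diels–Alder reaction of this imide with other dienes. The carbocycle C1–C6 is closed intermolecularly and suprafacially on both partners by the bonds C5–C6 and C3–C4, and the lactone bridge is carried over from the pyrone. The regiochemistry that the step needs is electronic: the ring oxygen and the methyl group on the pyrone carbon that becomes C3 make the other terminus (future C6) nucleophilic, so it bonds to the acrylimide β-carbon and the acyl-bearing carbon becomes C4. C3 and C6 are set together because the dienophile adds to one face of the diene, which leaves O3 and C7 cis as the bridge. C4 is set relative to them by the endo approach, with the acyl group under the diene and hence anti to the lactone bridge. The absolute sense comes from the ligand, whose tert-butyl group covers the Re face of the α-carbon so that the pyrone adds to the Si face and C4 becomes R. The adduct must not lose CO2, which is secured by staying at or below room temperature.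

Step 5
Reactants: 8 endo imide cycloadduct
Product: 9 S-ethyl (1R,4R,7R)-1-methyl-3-oxo-2-oxabicyclo[2.2.2]oct-5-ene-7-carbothioate
Conditions: EtSH, n-BuLi, THF, −78 to 0 °C
Reagents that add atoms: ethanethiol, CCS
Why: Acyl substitution by thiolate at the exocyclic imide carbonyl, the most electrophilic one; a lactone opened by thiolate would re-close, and the weakly basic thiolate should not epimerise C4.

Step 6
Reactants: 9 S-ethyl thioester
Product: 10 (1R,4R,7R)-7-acetyl-1-methyl-2-oxabicyclo[2.2.2]oct-5-en-3-one
Conditions: Me2CuLi (from MeLi and CuI, copper monoiodide), Et2O, −78 °C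
Reagents that add atoms: lithium dimethylcuprate, [Li+].C[Cu-]C
Why: Thioester-to-ketone substitution by a Gilman cuprate, which stops at the ketone and does not attack lactones at this temperature.

Step 7
Reactants: 10 bridged lactone methyl ketone
Product: 11 7-acetyl-5,6-dihydroxy-1-methyl-2-oxabicyclo[2.2.2]octan-3-one (hydroxyls on C1 and C2 cis to each other and syn to the lactone bridge; acetyl on C4 anti)
Conditions: OsO4 (cat.), N-methylmorpholine N-oxide, acetone/H2O, 0 °C to rt
Reagents that add atoms: osmium tetroxide, O=[Os](=O)(=O)=O (catalytic, re-formed from N-methylmorpholine N-oxide, C[N+]1([O-])CCOCC1); water, O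
Why: Catalytic syn-dihydroxylation; the alkene face turned toward the C4–C5 bridge is shielded by the endo acetyl group, so osmylation should occur syn to the O–C(=O) bridge and place both hydroxyls on the top face (sets C1 and C2), and neutral conditions with direct silylation limit migration of the lactone acyl group to O2.

Step 8
Reactants: 11 bridged lactone diol
Product: 12 bis(triethylsilyl) ether of 11 (O1 and O2 silylated)
Conditions: TESOTf, 2,6-lutidine, CH2Cl2, −78 to 0 °C
Reagents that add atoms: triethylsilyl trifluoromethanesulfonate, CC[Si](CC)(CC)OS(=O)(=O)C(F)(F)F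
Why: Silylation of both hindered secondary hydroxyls with the silyl triflate; triethylsilyl ethers should survive the basic and organometallic steps ahead and leave later with fluoride, without the acid that the epoxide would not tolerate.

Step 9
Reactants: 12 bis-silyl ether methyl ketone
Product: 13 C4 acetate (acetyl of 12 replaced by acetoxy with retention; acetoxy anti to the lactone bridge)
Conditions: m-CPBA, NaHCO3, CH2Cl2, rt
Reagents that add atoms: 3-chloroperoxybenzoic acid, OOC(=O)c1cccc(Cl)c1
Why: Baeyer–Villiger oxidation; the secondary carbon C4 migrates in preference to methyl and with retention, so the new C4–O bond stays on the bottom face, trans to O3.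

Step 10
Reactants: 13 bridged lactone C4 acetate
Product: 14 N-methoxy-N-methylamide diol (C7 amide on C6; C1 and C2 triethylsilyloxy and the tertiary C3 hydroxyl on the top face; C4 hydroxyl on the bottom face)
Conditions: MeNH(OMe)·HCl, i-PrMgCl, THF, −20 to 0 °C
Reagents that add atoms: N,O-dimethylhydroxylamine hydrochloride, CNOC.Cl
Why: The chloromagnesium amide opens the strained lactone by acyl–oxygen cleavage to the Weinreb amide and removes the C4 acetate by aminolysis in the same operation, freeing the tertiary C3 and secondary C4 hydroxyls.

Step 11
Reactants: 14 Weinreb amide diol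
Product: 16 epoxy Weinreb amide (C3–C4 epoxide on the top face; C1 and C2 triethylsilyloxy), via C4 mesylate 15 (not isolated)
Conditions: MsCl, Et3N, CH2Cl2, −20 °C; then K2CO3, MeOH, rt
Reagents that add atoms: methanesulfonyl chloride, CS(=O)(=O)Cl (atoms present in 15 only)
Why: Selective sulfonylation of the secondary hydroxyl, then intramolecular Williamson closure (3-exo-tet); in the chair with C7 equatorial the C3 alkoxide and the C4 mesylate are trans-diaxial, so C4 is inverted and the epoxide oxygen ends on the top face.

Step 12
Reactants: 16 epoxy Weinreb amide
Product: 17 epoxy methyl ketone (C7 acetyl on C6; otherwise as 16)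
Conditions: MeLi, THF, −78 °C
Reagents that add atoms: methyllithium, [Li]C
Why: Single addition to the Weinreb amide through the stable chelated tetrahedral intermediate; the epoxide and silyl ethers are inert at this temperature.

Step 13
Reactants: 17 epoxy methyl ketone
Product: 19 alkenyl triflate (C7 as C(OTf)=CH2; C1 and C2 triethylsilyloxy; top-face epoxide), via potassium enolate 18 (not isolated)
Conditions: KHMDS, THF, −78 °C; then PhNTf2, −78 to 0 °C
Reagents that add atoms: N-phenylbis(trifluoromethanesulfonimide), O=S(=O)(N(c1ccccc1)S(=O)(=O)C(F)(F)F)C(F)(F)F; potassium bis(trimethylsilyl)amide, C[Si](C)(C)[N-][Si](C)(C)C.[K+] (potassium present in 18 only)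
Why: Kinetic deprotonation at the methyl group (the tertiary, β-silyloxy C6–H is hindered) and O-sulfonylation of the enolate give the 2-substituted alkenyl triflate without touching C6.

Step 14
Reactants: 19 bis-silyl alkenyl triflate
Product: 20 alkenyl triflate cis-diol (free hydroxyls on C1 and C2, top face)
Conditions: HF·pyridine, pyridine, THF, 0 °C to rt
Reagents that add atoms: none
Why: Buffered fluoride cleaves both triethylsilyl ethers under conditions that should leave the alkenyl triflate and the epoxide intact.

Step 15
Reactants: 20 alkenyl triflate cis-diol
Product: 22 C1 acetate with free C2 hydroxyl, via cyclic orthoacetate 21 (not isolated)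
Conditions: MeC(OMe)3, pyridinium p-toluenesulfonate (cat.), CH2Cl2, rt; then AcOH/H2O, 0 °C to rt
Reagents that add atoms: trimethyl orthoacetate, COC(C)(OC)OC; water, O
Why: Orthoester exchange gives the cyclic orthoacetate, whose mild acid hydrolysis through the dioxolan-2-ylium ion and hemi-orthoester releases the ester on the axial oxygen; with the C6 substituent equatorial that oxygen is O1, so the acetate lands on C1 and O2 is freed, and the epoxide is deactivated toward acid by the flanking C2 oxygen.

Step 16
Reactants: 23 angelic acid ((2Z)-2-methylbut-2-enoic acid)
Product: 24 angelic 2,4,6-trichlorobenzoic anhydride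
Conditions: 2,4,6-trichlorobenzoyl chloride, Et3N, toluene, rt; Et3N·HCl filtered off, toluene solution divided for steps 17 and 20
Reagents that add atoms: 2,4,6-trichlorobenzoyl chloride, O=C(Cl)c1c(Cl)cc(Cl)cc1Cl
Why: Yamaguchi activation: the triethylammonium carboxylate displaces chloride from the aroyl chloride to give the mixed anhydride; no nucleophilic catalyst is present and the mixture stays at room temperature, so the (Z)-geometry is kept, and one batch serves both angeloylations.

Step 17
Reactants: 22 C1 acetate with free C2 hydroxyl; 24 angelic 2,4,6-trichlorobenzoic anhydride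
Product: 25 ring fragment (C1 acetate, C2 angelate, top-face epoxide, alkenyl triflate at C7)
Conditions: 24 (excess, toluene solution), Et3N, toluene, 80 °C
Reagents that add atoms: none
Why: Yamaguchi-type esterification: the C2 hydroxyl attacks the angeloyl carbonyl of 24 because the aroyl carbonyl is shielded by its two ortho chlorines; without a nucleophilic catalyst the angeloyl group is transferred with little Z to E isomerisation, and the amine takes up the liberated acid so that the epoxide is not exposed to it.

Step 18
Reactants: 26 (3R)-3-hydroxyoxolan-2-one
Product: 27 (3R)-4-methylpentane-1,3,4-triol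
Conditions: MeMgBr (excess), THF, 0 °C to rt
Reagents that add atoms: methylmagnesium bromide, C[Mg]Br
Why: Double Grignard addition to the lactone carbonyl after deprotonation of the hydroxyl gives the dimethylcarbinol; the stereocentre is not involved.

Step 19
Reactants: 27 (3R)-4-methylpentane-1,3,4-triol
Product: 28 (3R)-4-methyl-1-[(triethylsilyl)oxy]pentane-3,4-diol
Conditions: TESCl, imidazole, CH2Cl2, −40 to −20 °C
Reagents that add atoms: chlorotriethylsilane, CC[Si](Cl)(CC)CC
Why: Selective silylation of the primary hydroxyl over the hindered secondary and the tertiary ones at low temperature.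

Step 20
Reactants: 28 primary silyl ether diol; 24 angelic 2,4,6-trichlorobenzoic anhydride
Product: 29 (3R)-4-hydroxy-4-methyl-1-[(triethylsilyl)oxy]pentan-3-yl (2Z)-2-methylbut-2-enoate
Conditions: 24 (excess, toluene solution), Et3N, toluene, 80 °C
Reagents that add atoms: none
Why: The same mixed-anhydride esterification; only the secondary hydroxyl reacts, the tertiary one being inert under these conditions, and the amine buffer protects the primary silyl ether from the liberated acid.

Step 21
Reactants: 29 hydroxy angelate
Product: 30 (3R)-4-methyl-1,4-bis[(triethylsilyl)oxy]pentan-3-yl (2Z)-2-methylbut-2-enoate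
Conditions: TESOTf, 2,6-lutidine, CH2Cl2, −78 to 0 °C
Reagents that add atoms: triethylsilyl trifluoromethanesulfonate, CC[Si](CC)(CC)OS(=O)(=O)C(F)(F)F
Why: Silylation of the tertiary hydroxyl with the silyl triflate, so that the aldehyde of step 22 cannot close to a lactol.

Step 22
Reactants: 30 bis-silyl ether angelate
Product: 31 (3R)-4-methyl-1-oxo-4-[(triethylsilyl)oxy]pentan-3-yl (2Z)-2-methylbut-2-enoate
Conditions: (COCl)2, DMSO, CH2Cl2, −78 to −40 °C; then Et3N, −78 to 0 °C
Reagents that add atoms: none
Why: Swern conditions convert a primary triethylsilyl ether directly into the aldehyde (chloride-assisted desilylation on the activated sulfonium species) while tertiary silyl ethers persist; keeping the amine stage cold limits β-elimination of the angelate.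

Step 23
Reactants: 25 ring fragment alkenyl triflate; 31 side-chain aldehyde
Product: 32 11-O-triethylsilyl ether of 33 (8R)
Conditions: CrCl2, N-[2-((4S)-4-isopropyl-4,5-dihydro-1,3-oxazol-2-yl)-6-methylphenyl]methanesulfonamide, Et3N, THF, rt; then NiCl2 (cat.), 25, 31, rt
Reagents that add atoms: none
Why: Nozaki–Hiyama–Kishi coupling: nickel inserts into the alkenyl triflate, transmetallation gives an alkenylchromium species that adds only to the aldehyde, and the chiral sulfonamide on chromium is expected to direct addition to the Si face and set C8 as R, with esters, epoxide and silyl ether untouched.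

Step 24
Reactants: 32 11-O-triethylsilyl ether
Product: 33 CNP0105552.1
Conditions: HF·pyridine, pyridine, THF, 0 °C to rt
Reagents that add atoms: none
Why: Buffered fluoride removes the tertiary triethylsilyl ether; neither a base strong enough for acyl migration nor an acid strong enough to open the epoxide is present.

## Compound list

1 | 4-hydroxy-6-methyl-2H-pyran-2-one | CC1=CC(O)=CC(=O)O1 | starting material
2 | 6-methyl-2-oxo-2H-pyran-4-yl trifluoromethanesulfonate | CC1=CC(OS(=O)(=O)C(F)(F)F)=CC(=O)O1 | intermediate
3 | 6-methyl-2H-pyran-2-one | CC1=CC=CC(=O)O1 | intermediate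
4 | 1,3-oxazolidin-2-one | O=C1NCCO1 | starting material
5 | acryloyl chloride | C=CC(=O)Cl | starting material
6 | 3-(bromomagnesio)-1,3-oxazolidin-2-one (formed in the flask) | O=C1OCCN1[Mg]Br | intermediate
7 | 3-acryloyl-1,3-oxazolidin-2-one | C=CC(=O)N1CCOC1=O | intermediate
8 | 3-{[(1R,4R,7R)-1-methyl-3-oxo-2-oxabicyclo[2.2.2]oct-5-en-7-yl]carbonyl}-1,3-oxazolidin-2-one | O=C1[C@@H]2C[C@@H](C(=O)N3CCOC3=O)[C@](C)(O1)C=C2 | intermediate
9 | S-ethyl (1R,4R,7R)-1-methyl-3-oxo-2-oxabicyclo[2.2.2]oct-5-ene-7-carbothioate | O=C1[C@@H]2C[C@@H](C(=O)SCC)[C@](C)(O1)C=C2 | intermediate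
10 | (1R,4R,7R)-7-acetyl-1-methyl-2-oxabicyclo[2.2.2]oct-5-en-3-one | O=C1[C@@H]2C[C@@H](C(C)=O)[C@](C)(O1)C=C2 | intermediate
11 | 7-acetyl-5,6-dihydroxy-1-methyl-2-oxabicyclo[2.2.2]octan-3-one, hydroxyls syn to the lactone bridge, acetyl anti | O=C1[C@@H]2C[C@@H](C(C)=O)[C@](C)(O1)[C@H](O)[C@@H]2O | intermediate
12 | bis(triethylsilyl) ether of 11 | O=C1[C@@H]2C[C@@H](C(C)=O)[C@](C)(O1)[C@H](O[Si](CC)(CC)CC)[C@@H]2O[Si](CC)(CC)CC | intermediate
13 | 1-methyl-3-oxo-5,6-bis(triethylsilyloxy)-2-oxabicyclo[2.2.2]octan-7-yl acetate, acetoxy anti to the lactone bridge | O=C1[C@@H]2C[C@@H](OC(C)=O)[C@](C)(O1)[C@H](O[Si](CC)(CC)CC)[C@@H]2O[Si](CC)(CC)CC | intermediate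
14 | N-methoxy-N-methylamide diol (O1, O2 silylated; O3 top face; O4 bottom face) | CON(C)C(=O)[C@@H]1C[C@@H](O)[C@](C)(O)[C@H](O[Si](CC)(CC)CC)[C@@H]1O[Si](CC)(CC)CC | intermediate
15 | C4 methanesulfonate of 14 (formed in the flask) | CON(C)C(=O)[C@@H]1C[C@@H](OS(C)(=O)=O)[C@](C)(O)[C@H](O[Si](CC)(CC)CC)[C@@H]1O[Si](CC)(CC)CC | intermediate
16 | epoxy N-methoxy-N-methylamide (top-face C3–C4 epoxide) | CON(C)C(=O)[C@@H]1C[C@@H]2O[C@]2(C)[C@H](O[Si](CC)(CC)CC)[C@@H]1O[Si](CC)(CC)CC | intermediate
17 | epoxy methyl ketone | CC(=O)[C@@H]1C[C@@H]2O[C@]2(C)[C@H](O[Si](CC)(CC)CC)[C@@H]1O[Si](CC)(CC)CC | intermediate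
18 | potassium enolate of 17 (formed in the flask) | [K+].C=C([O-])[C@@H]1C[C@@H]2O[C@]2(C)[C@H](O[Si](CC)(CC)CC)[C@@H]1O[Si](CC)(CC)CC | intermediate
19 | alkenyl triflate, O1 and O2 silylated | C=C(OS(=O)(=O)C(F)(F)F)[C@@H]1C[C@@H]2O[C@]2(C)[C@H](O[Si](CC)(CC)CC)[C@@H]1O[Si](CC)(CC)CC | intermediate
20 | alkenyl triflate cis-diol | C=C(OS(=O)(=O)C(F)(F)F)[C@@H]1C[C@@H]2O[C@]2(C)[C@H](O)[C@@H]1O | intermediate
21 | cyclic methyl orthoacetate of 20 across O1 and O2 (formed in the flask; orthoester carbon unassigned) | C=C(OS(=O)(=O)C(F)(F)F)[C@@H]1C[C@@H]2O[C@]2(C)[C@H](OC3(C)OC)[C@@H]1O3 | intermediate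
22 | C1 acetate with free C2 hydroxyl | C=C(OS(=O)(=O)C(F)(F)F)[C@@H]1C[C@@H]2O[C@]2(C)[C@H](O)[C@@H]1OC(C)=O | intermediate
23 | angelic acid, (2Z)-2-methylbut-2-enoic acid | C/C=C(/C)C(=O)O | starting material
24 | angelic 2,4,6-trichlorobenzoic anhydride (one batch, kept as a filtered toluene solution) | C/C=C(/C)C(=O)OC(=O)c1c(Cl)cc(Cl)cc1Cl | intermediate
25 | ring fragment: C1 acetate, C2 angelate, top-face epoxide, C7 alkenyl triflate | C=C(OS(=O)(=O)C(F)(F)F)[C@@H]1C[C@@H]2O[C@]2(C)[C@H](OC(=O)/C(C)=C\C)[C@@H]1OC(C)=O | intermediate
26 | (3R)-3-hydroxyoxolan-2-one | O[C@@H]1CCOC1=O | starting material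
27 | (3R)-4-methylpentane-1,3,4-triol | OCC[C@@H](O)C(C)(C)O | intermediate
28 | (3R)-4-methyl-1-[(triethylsilyl)oxy]pentane-3,4-diol | CC[Si](CC)(CC)OCC[C@@H](O)C(C)(C)O | intermediate
29 | (3R)-4-hydroxy-4-methyl-1-[(triethylsilyl)oxy]pentan-3-yl (2Z)-2-methylbut-2-enoate | CC[Si](CC)(CC)OCC[C@@H](OC(=O)/C(C)=C\C)C(C)(C)O | intermediate
30 | (3R)-4-methyl-1,4-bis[(triethylsilyl)oxy]pentan-3-yl (2Z)-2-methylbut-2-enoate | CC[Si](CC)(CC)OCC[C@@H](OC(=O)/C(C)=C\C)C(C)(C)O[Si](CC)(CC)CC | intermediate
31 | (3R)-4-methyl-1-oxo-4-[(triethylsilyl)oxy]pentan-3-yl (2Z)-2-methylbut-2-enoate | O=CC[C@@H](OC(=O)/C(C)=C\C)C(C)(C)O[Si](CC)(CC)CC | intermediate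
32 | 11-O-triethylsilyl ether of 33 | C=C([C@H](O)C[C@@H](OC(=O)/C(C)=C\C)C(C)(C)O[Si](CC)(CC)CC)[C@@H]1C[C@@H]2O[C@]2(C)[C@H](OC(=O)/C(C)=C\C)[C@@H]1OC(C)=O | intermediate
33 | CNP0105552.1 (1R,2R,3S,4S,6S,8R,10R in the numbering used here) | C=C([C@H](O)C[C@@H](OC(=O)/C(C)=C\C)C(C)(C)O)[C@@H]1C[C@@H]2O[C@]2(C)[C@H](OC(=O)/C(C)=C\C)[C@@H]1OC(C)=O | target

## Step count and least certain steps

Total step count: 24. Longest linear sequence: 17 steps (1, 2, 4–15, 17, 23, 24) from compound 1.

**Step 4 (key step, proposed new method).**
- What may go wrong: the electron-poor pyrone may be too weak a diene even for the cationic copper–imide complex. The likely failures are loss of a proton from the zwitterionic adduct (Friedel–Crafts-type alkylation of the pyrone in place of ring closure), polymerisation of the acrylimide, erosion of endo or regiocontrol in a stepwise pathway, and CO2 extrusion on warming.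
- Fallback (known chemistry): the uncatalysed reaction type is used. Compound 3 is combined with purchasable (4S)-4-benzyl-3-acryloyl-1,3-oxazolidin-2-one under about 12 kbar in CH2Cl2 at room temperature. The auxiliary is not expected to control the face; it only makes the two endo adducts diastereomers. The one with the (1R,4R,7R) core, the benzyl-substituted endo adduct F1, is separated by chromatography or crystallisation and cleaved with LiSEt as in step 5.
- The fallback sets out from 3 and returns to the route at 9.

**Step 15.**
- What may go wrong: the hemi-orthoester may collapse with the wrong regiochemistry (acetate on O2) if the ring does not sit in the expected half-chair, and the acid may open the epoxide.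
- Fallback: from 20, a different selectivity rule reverses the order of the acylations. The dibutylstannylene acetal F2 (Bu2SnO, MeOH, reflux) is acylated at its equatorial oxygen, O2, with angelic anhydride to give the C2 angelate with free C1 hydroxyl F3. Acetylation (Ac2O, pyridine, 4-dimethylaminopyridine) then gives 25.
- The fallback sets out from 20 and returns at 25, so step 17 is not needed.

**Step 17.**
- What may go wrong: Z to E isomerisation to the tiglate during heating, migration of the acetyl group from the axial O1 to the equatorial O2 before acylation, and slow reaction of the hindered C2 hydroxyl.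
- Fallback: from 22, the angelate is built in place at low temperature. Esterification with 2-[bis(2,2,2-trifluoroethoxy)phosphoryl]propanoic acid (dicyclohexylcarbodiimide, CH2Cl2, 0 °C to rt) gives the phosphonate ester F4. Still–Gennari olefination with acetaldehyde (KHMDS, 18-crown-6, THF, −78 °C) then gives the (Z)-enoate.
- The fallback sets out from 22 and returns at 25.

**Step 23.**
- What may go wrong: poor facial selectivity at C8 if the ligand is mismatched with the C10 and C6 stereocentres, slow coupling of the hindered alkenyl triflate, and migration of the C10 angeloyl group to the new chromium alkoxide.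
- Fallback: from 25 and 31, an achiral coupling (CrCl2, NiCl2 cat., DMSO) gives the C8-epimeric alcohols F6. Oxidation with Dess–Martin periodinane gives the enone F7. Corey–Bakshi–Shibata reduction with the (S)-methyl oxazaborolidine and catecholborane (toluene, −78 °C), in which the α-branched alkenyl group acts as the large substituent, should give the 8R alcohol.
- The fallback sets out from 25 and 31 and returns at 32.

**Step 22.**
- What may go wrong: β-elimination of the angelate from the β-acyloxy aldehyde during the amine stage, and partial loss of the tertiary silyl ether.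
- Fallback: from 30, the primary silyl ether alone is cleaved (HF·pyridine, pyridine, THF, 0 °C) to the primary alcohol F5, which is oxidised without base by Dess–Martin periodinane buffered with NaHCO3.
- The fallback sets out from 30 and returns at 31.

## Further compounds

F1 | step 4 | (4S)-4-benzyl-3-{[(1R,4R,7R)-1-methyl-3-oxo-2-oxabicyclo[2.2.2]oct-5-en-7-yl]carbonyl}-1,3-oxazolidin-2-one | O=C1[C@@H]2C[C@@H](C(=O)N3[C@@H](Cc4ccccc4)COC3=O)[C@](C)(O1)C=C2
F2 | step 15 | dibutylstannylene acetal of 20 across O1 and O2 | C=C(OS(=O)(=O)C(F)(F)F)[C@@H]1C[C@@H]2O[C@]2(C)[C@H](O[Sn]3(CCCC)CCCC)[C@@H]1O3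
F3 | step 15 | C2 angelate with free C1 hydroxyl | C=C(OS(=O)(=O)C(F)(F)F)[C@@H]1C[C@@H]2O[C@]2(C)[C@H](OC(=O)/C(C)=C\C)[C@@H]1O
F4 | step 17 | C2 2-[bis(2,2,2-trifluoroethoxy)phosphoryl]propanoate of 22 | C=C(OS(=O)(=O)C(F)(F)F)[C@@H]1C[C@@H]2O[C@]2(C)[C@H](OC(=O)C(C)P(=O)(OCC(F)(F)F)OCC(F)(F)F)[C@@H]1OC(C)=O
F5 | step 22 | (3R)-1-hydroxy-4-methyl-4-[(triethylsilyl)oxy]pentan-3-yl (2Z)-2-methylbut-2-enoate | OCC[C@@H](OC(=O)/C(C)=C\C)C(C)(C)O[Si](CC)(CC)CC
F6 | step 23 | C8-epimeric mixture of 32 | C=C(C(O)C[C@@H](OC(=O)/C(C)=C\C)C(C)(C)O[Si](CC)(CC)CC)[C@@H]1C[C@@H]2O[C@]2(C)[C@H](OC(=O)/C(C)=C\C)[C@@H]1OC(C)=O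
F7 | step 23 | C8 ketone (enone) corresponding to 32 | C=C(C(=O)C[C@@H](OC(=O)/C(C)=C\C)C(C)(C)O[Si](CC)(CC)CC)[C@@H]1C[C@@H]2O[C@]2(C)[C@H](OC(=O)/C(C)=C\C)[C@@H]1OC(C)=O
A1 | alternative 1 | 3-[(4-methoxyphenyl)methoxy]-2-methylcyclohex-5-ene-1,2-diol, hydroxyls cis, ether trans | C1=CC[C@@H](OCc2ccc(OC)cc2)[C@](C)(O)[C@@H]1O
A2 | alternative 1 | N-hydroxy-2-(tert-butyldimethylsilyloxy)-3-(2,2,5,5-tetramethyl-1,3-dioxolan-4-yl)propanimidoyl chloride | ON=C(Cl)[C@H](O[Si](C)(C)C(C)(C)C)C[C@H]1OC(C)(C)OC1(C)C
A3 | alternative 1 | cis-fused isoxazoline carrying the whole carbon skeleton | O1N=C([C@H](O[Si](C)(C)C(C)(C)C)C[C@@H](O2)C(C)(C)OC2(C)C)[C@@H]3C[C@@H](OCc4ccc(OC)cc4)[C@](C)(O)[C@H](O)[C@@H]31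
A4 | alternative 2 | (1E)-1-(tert-butyldimethylsilyloxy)-2-methylbuta-1,3-diene | C=C/C(C)=C/O[Si](C)(C)C(C)(C)C
A5 | alternative 2 | (5R)-5-[(1R,2S,5R)-menthyloxy]furan-2(5H)-one | O=C1O[C@@H](O[C@@H]2C[C@H](C)CC[C@H]2C(C)C)C=C1
A6 | alternative 2 | cis-fused lactone acetal cycloadduct with C2 silyl ether | O=C1O[C@@H](O[C@@H]3C[C@H](C)CC[C@H]3C(C)C)[C@@H]2CC=C(C)[C@H](O[Si](C)(C)C(C)(C)C)[C@@H]21
A7 | alternative 3 | methyl 3-oxocyclobutane-1-carboxylate | COC(=O)C1CC(=O)C1
A8 | alternative 3 | 1-(trimethylsilyl)propyne | CC#C[Si](C)(C)C
A9 | alternative 3 | 2-methyl-3-(trimethylsilyl)cyclohex-2-enone with the C7 methyl ester on C6 | COC(=O)[C@@H]1CC([Si](C)(C)C)=C(C)C(=O)C1
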